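In this stirred vessel of constant volume, electrophile goes in as two equal portions onto nucleophile and free base, and the flasks differ in their free base. All amounts are fractions of the electrophile charged.

the same everywhere: electrophile 0.25 M (in portions, 2)

| run | nucleophile | free base | remark | time |
|---|---|---|---|---|
| dusk | 1 equiv | 2.1 equiv | run made earlier; portions every 80 min |  |
| spring | 1 equiv | 7.4 equiv | run made earlier; portions every 80 min |  |
| Monday's | 1.00 equiv | 3.00 equiv | the portions of electrophile follow each other after 80 min, the first at the start | 25 h |
| Saturday's | 1.00 equiv | 5.00 equiv | the portions of electrophile follow each other after 80 min, the first at the start | 25 h |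
| Friday's | 1.00 equiv | 6.00 equiv | the portions of electrophile follow each other after 80 min, the first at the start | 25 h |
| Sunday's | 1.00 equiv | 10.0 equiv | the portions of electrophile follow each other after 80 min, the first at the start | 25 h |

| run | time / h | target / % | electrophile / % |
|---|---|---|---|
| dusk | 1.00 | 36 | 15 |
| dusk | 2.50 | 43 | 53 |
| dusk | 5.00 | 44 | 42 |
| dusk | 8.00 | 50 | 36 |
| dusk | 10.0 | 49 | 30 |
| dusk | 15.0 | 49 | 18 |
| dusk | 20.0 | 49 | 15 |
| spring | 2.50 | 44 | 52 |
| spring | 5.00 | 52 | 39 |
| spring | 8.00 | 54 | 28 |
| spring | 10.0 | 56 | 23 |
| spring | 12.0 | 58 | 19 |
| spring | 15.0 | 58 | 13 |
| spring | 20.0 | 57 | 7 |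

(each reading ± 1.5 percentage points)

- what was read earlier has a scatter of 1.5 percentage points, one standard deviation
- "hardly changes" means that all values lie within two and a half points (for a concentration: within two and a half percent of the largest)

- amount of target at the end, in percent of the electrophile charged for Monday's, Saturday's, Friday's, Sunday's, in this order
- how the row runs (falls all the way / falls, then rises / rises, then falls / rises all the way / hardly changes)

The target first jumps, then stands still. At 2.50 h the dusk run has 43% and the spring run 44%, a difference of 1 percentage point against a scatter of 1.5 points. In the dusk run the target reads 49% at 10.0 h and 49% at 20.0 h, while the electrophile falls from 30% to 15%. So you can read the end of a flask from its plateau: 49.0% for the dusk run and 57.5% for the spring run, each the mean of the last two readings.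

Fold the free base into one number: the base position, a logarithmic interpolation coordinate, is the logarithm of a flask's free base relative to the dusk run, divided by the same logarithm for the spring run. The dusk run stands at zero and the spring run at one; two runs cannot test the logarithm, so it is a choice. Monday's stands at 0.283, Saturday's at 0.689, Friday's at 0.833 and Sunday's at 1.24. Placing each flask that far along the line between the plateaus, you get 51.4%, 54.9%, 56.1% and 59.5%, a row that rises all the way by 8.1 points.

The two readings at 2.50 h neither show nor exclude an effect of the free base at that time, so the base position is used on the plateaus. Sunday's, at 1.24, lies beyond the spring run, so its value is an extrapolation.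

The forecast gives 52%, 55.5%, 56.5% and 59.5%, rises all the way; its Monday's value lies 0.60 points above this reckoning. It adds: “A peak within this range is possible, but the data don't show one.”

The flasks give 52.8%, 56.3%, 57.5% and 60.1%: rises all the way.

    electrophile + nucleophile → acid set free + target (k = 0.00570 L mol⁻¹ s⁻¹)
    nucleophile + acid set free ⇌ protonated nucleophile, settled at all times (K = 36000 L mol⁻¹)
    acid set free + free base ⇌ salt of the base, settled at all times (K = 310 L mol⁻¹)
    electrophile + target → side product (k = 7.20 × 10⁻⁵ L mol⁻¹ s⁻¹)
    nucleophile ⇌ dormant form (K = 11.0, k = 4.80 × 10⁻⁴ s⁻¹)

At 25.0 h, Monday's flask makes target 1.06 times as fast as it uses it up, each step taken net. At base position 0.283, Monday's lies 1.4 points above the line between the plateaus, and Sunday's, at 1.24, lies 0.60 points above it.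

The readings are calculated on assumed constants; noise was put on by code.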